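The earlier runs and the new flask are simulated for substances that don't exist.

I counted this flask in molar days, substrate concentration times time, not in days. If the steps are bimolecular, as I assumed, a flask at equal equivalents runs the same curve, stretched by the ratio of concentrations, here 1.50.

- north-west: substrate 0.78 M; coupling partner 3 equiv; run made earlier
- flask: substrate 0.52 M; coupling partner 3.00 equiv; time 15 d

- north-west (time / d: mono adduct / %, double product / %): 0.333: 18.7, 0.6; 0.625: 20.4, 0.3; 1.04: 21.7, 1.1; 1.67: 22.4, 0.9; 2.50: 22.8, 1.8; 5.00: 22.9, 0.3

(standard deviation of a reading: 0.5 percentage points)

- a reading or a percentage of double product counts all its forms, free or not
- the reaction counts as stopped when no species that holds the substrate changes by six tenths of a point or more over the second half of the time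

* which holds at 15 d: what has brought the reaction to rest, or that it has not come to rest (it is still moving / the coupling partner has run out first / all of the substrate has reacted)
* how much mono adduct there is at 15 d, in percent of the substrate charged

On that clock I built a ladder. The lowest rung was the burst: the north-west reading at 0.333 d, which stands for 0.499 d in the flask, already held 18.7 % mono adduct. Next came the stop: between 2.50 d and 5.00 d the north-west mono adduct moved 0.1 percentage points against a scatter of 0.5 points, and that last reading stands for 7.50 d in the flask. The top rung, 15 d, lies 1.48 decades above the burst.

Taking the last mono adduct reading plus the mean double product reading, the north-west run had turned over about 23.7 % of its substrate against 3 equiv of coupling partner, so I inferred that the partner destroys itself at second order. Dividing that rate law by the coupling's removes time and concentration. I defined the burn number n: the constant of the partner's self-loss, both molecules counted, over the coupling constant, less one. With the partner gone, n times the log of the fraction of substrate left equals minus the log of one plus n times the equivalents. The north-west plateau lay 0.118 decades down, which gave n = 13.8. Concentration cancelled, so I expected 76.2 % substrate left, the partner out first, and mono adduct near 22.9 %.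

The forecast agreed on the end, the coupling partner has run out first, but gave 16.5 % mono adduct (from 13.5 % to 21 %), on this ground: “The ceiling then scales with concentration”. There we differed.

The outcome in the flask was that the coupling partner has run out first: at 15.0 d it held 22.7 % mono adduct, 76.1 % substrate, and 0 % of the partner's charge.

    substrate + coupling partner → mono adduct (k = 0.0950 M⁻¹ h⁻¹)
    coupling partner + mono adduct → double product (k = 0.0350 M⁻¹ h⁻¹)
    coupling partner + double product → triple product (k = 0.00460 M⁻¹ h⁻¹)
    coupling partner + double product → over-reaction product (k = 0.0400 M⁻¹ h⁻¹)
    crystals ⇌ double product, rate k5*(cs5 - [double product]) while solid is left; crystals form when [double product] > cs5 (solubility = 29.0 mM, k = 0.740 h⁻¹)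
    2 coupling partner → self-condensation product (k = 0.680 M⁻¹ h⁻¹)

A neighbouring flask, the same but with 0.750 equiv of coupling partner, took the same burn number, which gave 83.9 % substrate left. That flask held 84 % substrate and 15.7 % mono adduct at 15.0 d, with 0 % of its partner left.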